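**Strategy.** The oxolane ring of the target (O1, C2, C3, C3a, C7a) carries two alkenyl carbons, C7 of the pyranone and C1' of the side chain, cis at C7a and C2, with the oxygens on C3 and C3a on the same face. This all-cis array is the ring-opened form of an endo,endo-dioxygenated 7-oxanorbornene, the furan–vinylene carbonate adduct. In the key step an acrylate on the future O4 undergoes ring-rearrangement metathesis: the strained bicyclic olefin opens, one of its carbons closes onto the acrylate to form the C6=C7 bond and the pyranone, and the other becomes a vinyl group that is cross-metathesised in the same flask with the side-chain olefin.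

Key step: step 8

Remark on the chemistry: the absolute sense of the two catalyst-controlled steps (3 and 6) is assigned by analogy with the usual behaviour of these catalyst families and is to be checked on the first run by Mosher ester analysis of 5 and 11; both catalysts are accessible in either enantiomeric form, and the antipode is used if the sense is reversed.

**Step 1**
Reactants: 1 furan; 2 vinylene carbonate
Product: 3 endo furan–vinylene carbonate adduct (meso endo-3a,4,7,7a-tetrahydro-4,7-epoxy-1,3-benzodioxol-2-one)
Conditions: neat (furan in excess), sealed tube, 125 °C; endo isomer separated from the exo isomer by chromatography and crystallisation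
Reagents that add atoms: none
Why: Thermal Diels–Alder reaction of furan with the cis dienophile vinylene carbonate, which should give the cis-fused endo and exo carbonates side by side; the endo isomer (carbonate oxygens syn to the C=C bridge) is the one that later places both oxygens cis to the two alkenyl arms of the oxolane, and because the adduct is meso no absolute configuration is set here.

**Step 2**
Reactants: 3 endo furan–vinylene carbonate adduct
Product: 4 (1R,2R,3S,4S)-7-oxabicyclo[2.2.1]hept-5-ene-2,3-diol (meso; both hydroxyls endo)
Conditions: K2CO3 (0.2 equiv), MeOH, rt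
Reagents that add atoms: none
Why: Base-catalysed transesterification of the cyclic carbonate with methanol expels dimethyl carbonate and should release the endo,endo cis-diol without touching the stereocentres or the strained olefin.

**Step 3**
Reactants: 4 meso endo,endo diol
Product: 5 (1R,2S,3S,4S)-3-[(tert-butyldimethylsilyl)oxy]-7-oxabicyclo[2.2.1]hept-5-en-2-ol (both oxygens endo)
Conditions: TBSCl (2 equiv), iPr2NEt (1.25 equiv), (S)-N-[(R)-3,3-dimethylbutan-2-yl]-3,3-dimethyl-2-{[(1-methyl-1H-imidazol-2-yl)methyl]amino}butanamide (30 mol %), THF, −40 °C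
Reagents that add atoms: tert-butyldimethylsilyl chloride, CC(C)(C)[Si](C)(C)Cl
Why: Catalytic enantioselective silylation (desymmetrisation) of a cyclic meso cis-1,2-diol, in which the hydrogen-bonding amino-acid-derived Lewis-base catalyst selects one enantiotopic hydroxyl, here the one on C3, and thereby fixes the absolute configuration of all four ring stereocentres at once.

**Step 4**
Reactants: 5 mono-silyl ether
Product: 6 (1R,2S,3R,4S)-3-[(tert-butyldimethylsilyl)oxy]-7-oxabicyclo[2.2.1]hept-5-en-2-yl prop-2-enoate
Conditions: acryloyl chloride (1.5 equiv), iPr2NEt (2 equiv), CH2Cl2, −78 → 0 °C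
Reagents that add atoms: acryloyl chloride, C=CC(=O)Cl
Why: O-Acylation of the remaining endo hydroxyl with an acid chloride under cold conditions with a non-nucleophilic base, chosen so that the silyl group does not migrate between the cis oxygens, which would racemise the material.

**Step 5**
Reactants: 7 acrolein
Product: 8 prop-2-ene-1,1-diyl dibenzoate
Conditions: (PhCO)2O (1.0 equiv), H2SO4 (cat.), CH2Cl2, 0 °C → rt
Reagents that add atoms: benzoic anhydride, O=C(OC(=O)c1ccccc1)c1ccccc1
Why: Acid-catalysed acylal formation, the 1,1-addition of a carboxylic anhydride across the aldehyde carbonyl, which should give the allylic gem-dibenzoate without any co-product.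

**Step 6**
Reactants: 9 ethanol (3 equiv); 8 prop-2-ene-1,1-diyl dibenzoate
Product: 11 (2R,3S)-3-(benzoyloxy)pent-4-en-2-ol, via acetaldehyde 10 (not isolated)
Conditions: [Ir(cod)Cl]2 (2.5 mol %), (S)-SEGPHOS (5 mol %), 4-cyano-3-nitrobenzoic acid (10 mol %), Cs2CO3 (20 mol %), THF, 90 °C, sealed tube
Reagents that add atoms: none
Why: Iridium-catalysed transfer-hydrogenative carbonyl (α-benzoyloxy)allylation from the alcohol oxidation level, in which ethanol is dehydrogenated to acetaldehyde, the resulting hydride complex ionises one benzoate of 8 to an (E)-σ-(benzoyloxy)allyl iridium species, and this adds to the aldehyde through a closed chair-like transition state that gives the anti relation of C2 and C3 while the chiral cyclometallated bisphosphine complex selects the aldehyde face.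

**Step 7**
Reactants: 11 (2R,3S)-3-(benzoyloxy)pent-4-en-2-ol
Product: 12 (3S,4R)-4-acetoxypent-1-en-3-yl benzoate
Conditions: Ac2O, pyridine, DMAP (cat.), CH2Cl2, 0 °C
Reagents that add atoms: acetic anhydride, CC(=O)OC(C)=O
Why: Nucleophile-catalysed acetylation of the secondary alcohol, run cold and fast so that the neighbouring benzoate does not migrate, with no stereocentre touched.

**Step 8**
Reactants: 6 oxanorbornenyl acrylate; 12 (3S,4R)-4-acetoxypent-1-en-3-yl benzoate (3 equiv)
Product: 15 silyl-protected target (2R,3S,4E)-2-acetoxy-5-[(2S,3R,3aS,7aR)-3-(tert-butyldimethylsilyloxy)-5-oxo-2,3,3a,7a-tetrahydro-5H-furo[3,2-b]pyran-2-yl]pent-4-en-3-yl benzoate, via divinyl oxolane acrylate 13 (not isolated), via vinyl lactone 14 (not isolated)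
Conditions: second-generation Hoveyda–Grubbs catalyst RuCl2(H2IMes)(=CH–C6H4-2-OiPr) (5 mol %), ethylene (1 atm), CH2Cl2 (0.01 M), rt; then argon purge, concentration to 0.1 M, 12 (3 equiv), further catalyst (5 mol %), 40 °C
Reagents that add atoms: none
Why: Ring-rearrangement metathesis followed in the same flask by cross-metathesis: ruthenium methylidene adds to the strained C5=C6 bond of 6 on its open exo face, cycloreversion opens the bicycle to the all-cis 2,5-divinyl oxolane 13 (or its ruthenium alkylidene), and the carbene on the former C6, next to C1, closes onto the acrylate on C2 by [2+2] and retro-[2+2], which forms the C6=C7 bond of the pyranone (product numbering) and gives 14. The closest known reaction type is the domino ring-opening/ring-closing metathesis of 7-oxanorbornenes that carry a tethered olefin, combined with the standard ring-closing metathesis of acrylates to α,β-unsaturated δ-lactones and a subsequent olefin cross-metathesis. The pyranone is the only ring closed, by ring-closing metathesis to a six-membered ring with an endocyclic Z olefin, and it is necessarily cis-fused because the acrylate and the carbene sit on the same face of the oxolane. No stereocentre is created: C2, C3, C3a and C7a are the four sp3 carbons of the endo Diels–Alder adduct, whose former bridge enforces the cis relation of C2 and C7a and whose endo oxygens end up cis to both alkenyl arms; the only new stereo element, the E side-chain olefin, is set by thermodynamic control in the cross-metathesis of two allylically branched partners. The step needs ring closure to outrun ring-opening polymerisation (ethylene and high dilution in the first stage), the six-membered lactone to form instead of a bridged seven-membered one (only the carbene at the former C6 reaches the acrylate without strain), and cross- over homo-coupling in the second stage (excess of the slowly dimerising 12, while the conjugated lactone olefin is inert).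

**Step 9**
Reactants: 15 silyl-protected target
Product: 16 target, (2R,3S,4E)-2-acetoxy-5-[(2S,3R,3aR,7aR)-3-hydroxy-5-oxo-2,3,3a,7a-tetrahydro-5H-furo[3,2-b]pyran-2-yl]pent-4-en-3-yl benzoate
Conditions: HF·pyridine, pyridine, THF, 0 °C → rt
Reagents that add atoms: none
Why: Fluoride-mediated cleavage of the silyl ether under buffered acidic conditions, which should leave the acetate, the benzoate and the unsaturated lactone intact and avoids a base-induced intramolecular oxa-Michael addition of the freed C3 hydroxyl to C7.

**Compound list**

1 | furan | c1ccoc1 | starting material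
2 | vinylene carbonate (1,3-dioxol-2-one) | O=C1OC=CO1 | starting material
3 | endo furan–vinylene carbonate adduct, meso endo-3a,4,7,7a-tetrahydro-4,7-epoxy-1,3-benzodioxol-2-one | C1=C[C@@H]2O[C@H]1[C@@H]1OC(=O)O[C@H]21 | intermediate
4 | (1R,2R,3S,4S)-7-oxabicyclo[2.2.1]hept-5-ene-2,3-diol, meso, both hydroxyls endo | C1=C[C@@H]2O[C@H]1[C@H](O)[C@@H]2O | intermediate
5 | (1R,2S,3S,4S)-3-[(tert-butyldimethylsilyl)oxy]-7-oxabicyclo[2.2.1]hept-5-en-2-ol, both oxygens endo | C1=C[C@@H]2O[C@H]1[C@H](O)[C@@H]2O[Si](C)(C)C(C)(C)C | intermediate
6 | (1R,2S,3R,4S)-3-[(tert-butyldimethylsilyl)oxy]-7-oxabicyclo[2.2.1]hept-5-en-2-yl prop-2-enoate | C1=C[C@@H]2O[C@H]1[C@H](OC(=O)C=C)[C@@H]2O[Si](C)(C)C(C)(C)C | intermediate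
7 | acrolein | C=CC=O | starting material
8 | prop-2-ene-1,1-diyl dibenzoate | C=CC(OC(=O)c1ccccc1)OC(=O)c1ccccc1 | intermediate
9 | ethanol | CCO | starting material
10 | acetaldehyde | CC=O | intermediate
11 | (2R,3S)-3-(benzoyloxy)pent-4-en-2-ol | C[C@@H](O)[C@H](C=C)OC(=O)c1ccccc1 | intermediate
12 | (3S,4R)-4-acetoxypent-1-en-3-yl benzoate | CC(=O)O[C@H](C)[C@H](C=C)OC(=O)c1ccccc1 | intermediate
13 | all-cis 4-[(tert-butyldimethylsilyl)oxy]-2,5-divinyloxolan-3-yl prop-2-enoate (ring-opened triene) | C=C[C@@H]1O[C@H](C=C)[C@H](OC(=O)C=C)[C@@H]1O[Si](C)(C)C(C)(C)C | intermediate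
14 | (2S,3R,3aS,7aR)-3-[(tert-butyldimethylsilyl)oxy]-2-vinyl-2,3,3a,7a-tetrahydro-5H-furo[3,2-b]pyran-5-one | C=C[C@@H]1O[C@@H]2C=CC(=O)O[C@@H]2[C@@H]1O[Si](C)(C)C(C)(C)C | intermediate
15 | (2R,3S,4E)-2-acetoxy-5-[(2S,3R,3aS,7aR)-3-(tert-butyldimethylsilyloxy)-5-oxo-2,3,3a,7a-tetrahydro-5H-furo[3,2-b]pyran-2-yl]pent-4-en-3-yl benzoate | CC(=O)O[C@H](C)[C@H](/C=C/[C@@H]1O[C@@H]2C=CC(=O)O[C@@H]2[C@@H]1O[Si](C)(C)C(C)(C)C)OC(=O)c1ccccc1 | intermediate
16 | (2R,3S,4E)-2-acetoxy-5-[(2S,3R,3aR,7aR)-3-hydroxy-5-oxo-2,3,3a,7a-tetrahydro-5H-furo[3,2-b]pyran-2-yl]pent-4-en-3-yl benzoate | CC(=O)O[C@H](C)[C@H](/C=C/[C@@H]1O[C@@H]2C=CC(=O)O[C@@H]2[C@@H]1O)OC(=O)c1ccccc1 | target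

**Totals.** Total step count: 9. Longest linear sequence: 6 steps (1, 2, 3, 4, 8, 9); the side-chain branch (5, 6, 7) joins at step 8.

**Steps most likely to fail**

Step 8 (key step). The strained olefin may oligomerise by ring-opening metathesis before the acrylate closes. More likely, the second stage may stall at the vinyl lactone, because both olefins are allylically oxygenated and the vinyl group is flanked by the cis silyl ether. The fallback sets out from 6 and separates the two events. The rearrangement alone is run under ethylene and vinyl lactone 14 is isolated. Its silyl ether is cleaved first (HF·pyridine, THF) to (2S,3R,3aR,7aR)-3-hydroxy-2-vinyl-2,3,3a,7a-tetrahydro-5H-furo[3,2-b]pyran-5-one F1. F1 is less hindered and has a free homoallylic hydroxyl that can assist the ruthenium carbene; it is cross-metathesised with 12 (second-generation Hoveyda–Grubbs catalyst, CH2Cl2, 40 °C), so the coupling runs on the unprotected alcohol. The fallback comes back to the route at 16.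

Step 3. The catalyst may discriminate poorly between the enantiotopic hydroxyls of the rigid bicyclic diol, or the silyl group may migrate between the cis oxygens and erode the enantiomeric purity. The fallback sets out from 4 and replaces the chemical catalyst by an enzyme. Lipase-mediated transesterification (immobilised Candida antarctica lipase B, vinyl acetate, tert-butyl methyl ether, rt; the enzyme is chosen from a screen of commercial lipases for acetylation at O2) should give (1R,2R,3R,4S)-3-hydroxy-7-oxabicyclo[2.2.1]hept-5-en-2-yl acetate F2. Silylation of the remaining hydroxyl (TBSOTf, 2,6-lutidine, CH2Cl2, −78 °C) gives (1R,2S,3R,4S)-3-[(tert-butyldimethylsilyl)oxy]-7-oxabicyclo[2.2.1]hept-5-en-2-yl acetate F3. Reductive removal of the acetate (iBu2AlH, CH2Cl2, −78 °C) then comes back to the route at 5.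

Step 6. The benzoate may shift to the neighbouring alkoxide under the basic conditions at 90 °C, or facial and anti selectivity may be insufficient with the very small aldehyde. The fallback takes the carbinol centre from the chiral pool. It sets out not from a compound of the route but from commercial methyl (R)-lactate F4, which replaces 7, 8 and 9. Silylation (TBSCl, imidazole, DMF) gives methyl (R)-2-[(tert-butyldimethylsilyl)oxy]propanoate F5. Half-reduction (iBu2AlH, CH2Cl2, −78 °C) gives (R)-2-[(tert-butyldimethylsilyl)oxy]propanal F6. Addition of vinylmagnesium bromide (THF, −78 °C) under Felkin–Anh control should give mainly the anti alcohol (3S,4R)-4-[(tert-butyldimethylsilyl)oxy]pent-1-en-3-ol F7. Benzoylation (PhCOCl, pyridine) gives (3S,4R)-4-[(tert-butyldimethylsilyl)oxy]pent-1-en-3-yl benzoate F8, at which stage the minor syn isomer is removed. Acidic desilylation (aqueous HF, MeCN) comes back to the route at 11.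

**Further compounds**

F1 | step 8 | (2S,3R,3aR,7aR)-3-hydroxy-2-vinyl-2,3,3a,7a-tetrahydro-5H-furo[3,2-b]pyran-5-one | C=C[C@@H]1O[C@@H]2C=CC(=O)O[C@@H]2[C@@H]1O
F2 | step 3 | (1R,2R,3R,4S)-3-hydroxy-7-oxabicyclo[2.2.1]hept-5-en-2-yl acetate | C1=C[C@@H]2O[C@H]1[C@H](OC(C)=O)[C@@H]2O
F3 | step 3 | (1R,2S,3R,4S)-3-[(tert-butyldimethylsilyl)oxy]-7-oxabicyclo[2.2.1]hept-5-en-2-yl acetate | C1=C[C@@H]2O[C@H]1[C@H](OC(C)=O)[C@@H]2O[Si](C)(C)C(C)(C)C
F4 | step 6 | methyl (R)-lactate | C[C@@H](O)C(=O)OC
F5 | step 6 | methyl (R)-2-[(tert-butyldimethylsilyl)oxy]propanoate | C[C@@H](O[Si](C)(C)C(C)(C)C)C(=O)OC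
F6 | step 6 | (R)-2-[(tert-butyldimethylsilyl)oxy]propanal | C[C@@H](O[Si](C)(C)C(C)(C)C)C=O
F7 | step 6 | (3S,4R)-4-[(tert-butyldimethylsilyl)oxy]pent-1-en-3-ol | C[C@@H](O[Si](C)(C)C(C)(C)C)[C@H](C=C)O
F8 | step 6 | (3S,4R)-4-[(tert-butyldimethylsilyl)oxy]pent-1-en-3-yl benzoate | C[C@@H](O[Si](C)(C)C(C)(C)C)[C@H](C=C)OC(=O)c1ccccc1
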